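The ring-fusion bond C8–C9 carries the whole plan (locants in the remark below). C9 lies between C1 and C10, and C8 is flanked by C12, which carries the ring-B oxygen O11. C9 is therefore made the α-carbon of a β-keto ester (C1 ketone, C10 carboxyl) and C8 the secondary carbon of a Sharpless epoxide. With the keto ester hung on the C16 hydroxyl, base closes a temporary δ-lactone by C8–C9 alkylation with inversion at C8. The C12 alkoxide then takes over the acyl group, giving the ring-B γ-lactone and free C16–OH, while C9 settles trans. Ring A is closed later by metathesis at C3=C4; (S)-linalool supplies C4–C8.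

Key step: step 8

Remark (locants): ring A = nine-membered carbocycle C1(=CH2)–C2H2–C3H=C4H–C5(CH3)(OH)–C6H2–C7H2–C8H–C9H; ring B = tetrahydrofuran C8–C9–C10H2–O11–C12; C13 = first dienyl carbon on C12; C16 = CH2O(stearoyl) on C12. Target: 5S, 8S, 9R, 12R, C3=C4 Z, dienyl E, rings trans-fused.
Assumption: (S)-(+)-linalool of high enantiomeric purity is taken as a purchasable chiral-pool material.

Step 1
Reactants: 1 (S)-(+)-linalool
Product: 2 (3S)-3,7-dimethyl-3-(triethylsilyloxy)octa-1,6-diene
Conditions: TESOTf, 2,6-lutidine, CH2Cl2, −78 → 0 °C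
Reagents that add atoms: triethylsilyl trifluoromethanesulfonate, CC[Si](CC)(CC)OS(=O)(=O)C(F)(F)F
Why: Silyl triflate silylation masks the hindered tertiary C5–OH, which would otherwise form a lactol after step 2, add to the enoate of step 3 or open the epoxide of step 5; the C5 stereocentre is untouched.

Step 2
Reactants: 2 (3S)-3,7-dimethyl-3-(triethylsilyloxy)octa-1,6-diene
Product: 3 (4S)-4-methyl-4-(triethylsilyloxy)hex-5-enal
Conditions: O3, CH2Cl2, −78 °C (Sudan Red 7B end-point); then Me2S, −78 °C → rt
Reagents that add atoms: ozone, [O-][O+]=O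
Why: Chemoselective ozonolysis, since the electron-rich trisubstituted alkene is cleaved much faster than the vinyl group beside the quaternary silyloxy carbon, and reductive work-up gives the C8 aldehyde.

Step 3
Reactants: 3 (4S)-4-methyl-4-(triethylsilyloxy)hex-5-enal; 4 ethyl 2-(diethoxyphosphoryl)acrylate; 5 4-methoxybenzyl alcohol
Product: 7 ethyl (2E,6S)-2-[(4-methoxybenzyloxy)methyl]-6-methyl-6-(triethylsilyloxy)octa-2,7-dienoate, via phosphonate carbanion 6 (not isolated)
Conditions: 5, NaH, THF, 0 °C; 4, 0 °C; then 3, −20 °C → rt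
Reagents that add atoms: none
Why: Tandem oxa-Michael addition/Horner–Wadsworth–Emmons olefination, in which the alkoxide adds to the vinylphosphonate and the resulting α-substituted phosphonoacetate anion olefinates the aldehyde with the usual preference for the ester trans to the alkyl chain, placing the future C16 trans and the C13 arm cis to C7.

Step 4
Reactants: 7 ethyl (2E,6S)-2-[(4-methoxybenzyloxy)methyl]-6-methyl-6-(triethylsilyloxy)octa-2,7-dienoate
Product: 8 (2Z,6S)-2-[(4-methoxybenzyloxy)methyl]-6-methyl-6-(triethylsilyloxy)octa-2,7-dien-1-ol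
Conditions: i-Bu2AlH, CH2Cl2, −78 °C; aq. potassium sodium tartrate
Reagents that add atoms: none
Why: DIBAL-H 1,2-reduction of the enoate gives the allylic alcohol (CH2OH trans to the chain) without touching the alkene geometry.

Step 5
Reactants: 8 (2Z,6S)-2-[(4-methoxybenzyloxy)methyl]-6-methyl-6-(triethylsilyloxy)octa-2,7-dien-1-ol
Product: 9 [(2R,3S)-2-[(4-methoxybenzyloxy)methyl]-3-[(3S)-3-methyl-3-(triethylsilyloxy)pent-4-enyl]oxiran-2-yl]methanol
Conditions: Ti(OiPr)4 (10 mol%), L-(+)-diethyl tartrate (12 mol%), t-BuOOH (decane), 4 Å molecular sieves, CH2Cl2, −20 °C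
Reagents that add atoms: tert-butyl hydroperoxide, CC(C)(C)OO
Why: Sharpless asymmetric epoxidation of an E-type 2,3-disubstituted allylic alcohol, in which L-(+)-diethyl tartrate should deliver oxygen to the face that turns (E)-hex-2-en-1-ol into its (2S,3S)-epoxide, here setting C12 (R) and C8 (S, to be inverted in step 8) while the ethers and the vinyl group stay inert.

Step 6
Reactants: 10 Meldrum's acid; 11 but-3-enoic acid
Product: 12 5-(1-hydroxybut-3-enylidene)-2,2-dimethyl-1,3-dioxane-4,6-dione
Conditions: DCC, DMAP, CH2Cl2, 0 °C → rt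
Reagents that add atoms: none
Why: Carbodiimide-mediated C-acylation of Meldrum's acid (Oikawa–Yonemitsu acylation) at 0 °C, where the β,γ-double bond should stay out of conjugation.

Step 7
Reactants: 9 [(2R,3S)-2-[(4-methoxybenzyloxy)methyl]-3-[(3S)-3-methyl-3-(triethylsilyloxy)pent-4-enyl]oxiran-2-yl]methanol; 12 5-(1-hydroxybut-3-enylidene)-2,2-dimethyl-1,3-dioxane-4,6-dione
Product: 14 {(2S,3S)-2-[(4-methoxybenzyloxy)methyl]-3-[(3S)-3-methyl-3-(triethylsilyloxy)pent-4-enyl]oxiran-2-yl}methyl 3-oxohex-5-enoate, via but-3-enoylketene 13 (not isolated)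
Conditions: toluene, 90 °C
Reagents that add atoms: none
Why: Thermolysis of the acyl Meldrum's acid loses acetone and CO2 to give an acylketene that the primary hydroxyl traps under neutral conditions tolerated by the epoxide (acylketene acylation; the changed descriptor at the oxirane carbon is a priority effect only).

Step 8
Reactants: 14 {(2S,3S)-2-[(4-methoxybenzyloxy)methyl]-3-[(3S)-3-methyl-3-(triethylsilyloxy)pent-4-enyl]oxiran-2-yl}methyl 3-oxohex-5-enoate
Product: 16 (3R,4S,5R)-3-(but-3-enoyl)-5-(hydroxymethyl)-5-[(4-methoxybenzyloxy)methyl]-4-[(3S)-3-methyl-3-(triethylsilyloxy)pent-4-enyl]dihydrofuran-2(3H)-one, via hydroxy-δ-lactone 15 (not isolated)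
Conditions: KOt-Bu (1.0 equiv), THF/t-BuOH (4:1), 0 → 45 °C; AcOH quench
Reagents that add atoms: none
Why: KOt-Bu deprotonates C9 and the β-keto ester enolate attacks the epoxide at its secondary carbon C8 anti to the C–O bond, closing a six-membered hydroxy-δ-lactone; the C12 alkoxide so released adds to the lactone carbonyl C10 and expels the primary C16 alkoxide, an O-to-O acyl shift that leaves the five-membered γ-lactone of ring B. The closest known reaction type is the intramolecular C-alkylation of a stabilised carbanion by a tethered epoxide (epoxy-malonate and Stork epoxynitrile cyclisations), followed by ordinary translactonisation. The δ-lactone closes 6-endo-tet with respect to the epoxide (6-enolexo for the keto enolate) and the γ-lactone then forms by 5-exo-trig acyl transfer. C8 is set by stereospecific inversion of the epoxide carbon made in step 5, so its relation to C12 follows from the alkene geometry of step 3 and the tartrate; C9 stays acidic between two carbonyls and should equilibrate to the isomer with the acyl group trans to the C8 chain. The step needs attack at C8 and not at C12, C- and not O-alkylation and an unmoved allyl double bond: C12 is fully substituted and carries two CH2O groups, which shuts down substitution there, C-attack gives a six-membered ring where O-attack would need an eight-membered one, and one equivalent of base holds substrate and product as mono-enolates that cannot carry the double bond into conjugation. The acyl shift is driven by the stability of the γ-lactone and of the primary alkoxide.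

Step 9
Reactants: 16 keto lactone alcohol
Product: 17 C16 tert-butyldimethylsilyl ether of the keto lactone
Conditions: TBSCl, imidazole, DMF, 0 °C
Reagents that add atoms: tert-butyldimethylsilyl chloride, CC(C)(C)[Si](C)(C)Cl
Why: Silylation of the only free (primary) hydroxyl keeps C16–OH out of the sulfonylation of step 11, and imidazole is too weak a base to move the allyl double bond.

Step 10
Reactants: 17 C16 tert-butyldimethylsilyl ether of the keto lactone
Product: 18 silylated triol (C1 carbinol as epimer mixture; C10 primary OH; C12 tertiary OH)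
Conditions: LiAlH4, THF, −20 → 0 °C; aq. potassium sodium tartrate
Reagents that add atoms: none
Why: Hydride reduction opens the lactone to the C10 primary/C12 tertiary diol and reduces the ketone to the C1 carbinol (re-oxidised in step 12), which fixes C9 as a non-acidic stereocentre in its trans arrangement.

Step 11
Reactants: 18 silylated triol
Product: 20 ring-B tetrahydrofuran with C1 carbinol, via primary tosylate 19 (not isolated)
Conditions: TsCl, Et3N, DMAP (cat.), CH2Cl2, 0 °C; concentrate; KOt-Bu, THF, 0 °C → rt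
Reagents that add atoms: 4-toluenesulfonyl chloride, Cc1ccc(cc1)S(=O)(=O)Cl (its atoms stay in intermediate 19 and leave as tosylate)
Why: Selective sulfonylation of the primary C10–OH followed by intramolecular Williamson etherification by the C12 alkoxide (5-exo-tet) closes ring B, with no stereocentre involved because C10 is a CH2 and the C12–O bond is kept.

Step 12
Reactants: 20 ring-B tetrahydrofuran with C1 carbinol
Product: 21 ring-B allyl ketone (C1=O; C5–OTES, C13–OPMB, C16–OTBS)
Conditions: Dess–Martin periodinane, pyridine, CH2Cl2, 0 °C → rt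
Reagents that add atoms: none
Why: Dess–Martin oxidation returns the allyl ketone under non-basic conditions that should neither conjugate the double bond nor disturb C9, whose trans arrangement is in any case the thermodynamic one.

Step 13
Reactants: 21 ring-B allyl ketone
Product: 22 keto diol (C16–OH and C5–OH free, C13–OPMB)
Conditions: HF·pyridine, pyridine, THF, 0 °C → rt
Reagents that add atoms: none
Why: Fluoride cleavage of both silyl ethers frees C16–OH and the tertiary allylic C5–OH, whose free hydroxyl should make the hindered vinyl group a far better metathesis partner than its silyl ether; the PMB ether survives.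

Step 14
Reactants: 22 keto diol
Product: 23 bicyclic keto diol (rings A and B trans-fused, C1 ketone, C3=C4 Z)
Conditions: second-generation Grubbs catalyst (H2IMes)(PCy3)Cl2Ru=CHPh (10 mol%), 1,4-benzoquinone (20 mol%), toluene (1 mM), 80 °C
Reagents that add atoms: none
Why: Ring-closing metathesis between the allyl ketone and the vinyl carbinol closes ring A at C3=C4 with the Z geometry imposed by the nine-membered ring, helped by the trans arms on ring B, the sp2 centre C1 and high dilution, and with C1 still a ketone there is no 1,1-disubstituted alkene that could close a seven-membered ring instead.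

Step 15
Reactants: 23 bicyclic keto diol
Product: 24 bicyclic diol with exocyclic methylene at C1
Conditions: Tebbe reagent Cp2Ti(μ-Cl)(μ-CH2)AlMe2 (3.5 equiv), pyridine, THF/toluene, −40 → 0 °C; aq. NaOH
Reagents that add atoms: Tebbe reagent, C[Al-]1(C)C[Ti](C2C=CC=C2)(C2C=CC=C2)[Cl+]1
Why: Tebbe methylenation converts the enolisable β,γ-unsaturated ketone into the exocyclic alkene without base, so neither C9 nor the skipped double bond is disturbed, and the two hydroxyls only consume reagent as titanium alkoxides that return on work-up.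

Step 16
Reactants: 24 bicyclic diol with exocyclic methylene at C1; 25 stearoyl chloride
Product: 26 C16 stearate with C13 PMB ether
Conditions: pyridine, DMAP (cat.), CH2Cl2, −20 → 0 °C
Reagents that add atoms: none
Why: Acylation with the acid chloride under nucleophilic catalysis is selective for the primary C16–OH over the tertiary allylic C5–OH.

Step 17
Reactants: 26 C16 stearate with C13 PMB ether
Product: 27 C16 stearate with free C13 primary alcohol
Conditions: DDQ, CH2Cl2/pH 7 phosphate buffer (10:1), 0 °C
Reagents that add atoms: none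
Why: Oxidative PMB cleavage by DDQ under buffered conditions should spare the ester, the tertiary alcohol and the skipped diene, and the alcohol is oxidised at once in step 18 to rule out a 1,3-acyl shift between the two CH2O arms on C12.

Step 18
Reactants: 27 C16 stearate with free C13 primary alcohol
Product: 28 C13 aldehyde
Conditions: Dess–Martin periodinane, pyridine, CH2Cl2, 0 °C
Reagents that add atoms: none
Why: Dess–Martin oxidation gives an α-alkoxy aldehyde that has no α-hydrogen and so can neither epimerise nor eliminate.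

Step 19
Reactants: 28 C13 aldehyde; 29 (triphenylphosphoranylidene)acetaldehyde
Product: 30 (E)-enal (C13=C14)
Conditions: toluene, 80 °C
Reagents that add atoms: none
Why: Wittig olefination with the stabilised formyl ylide gives the E-enal, E selectivity being normal for stabilised ylides.

Step 20
Reactants: 30 (E)-enal; 31 isopropyltriphenylphosphonium iodide
Product: 33 target CNP0274030.1, via isopropylidene ylide 32 (not isolated)
Conditions: 31, n-BuLi, THF, 0 °C; then 30, −78 → 0 °C
Reagents that add atoms: none
Why: Wittig olefination of the enal with the non-stabilised isopropylidene ylide adds 1,2 and forms the trisubstituted alkene, which has no geometry to control, completing the E-diene, and at low temperature the ylide should spare the stearate and the free tertiary alcohol.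

Compound list
1 | (S)-(+)-linalool | C=C[C@@](C)(O)CCC=C(C)C | starting material
2 | (3S)-3,7-dimethyl-3-(triethylsilyloxy)octa-1,6-diene | C=C[C@@](C)(O[Si](CC)(CC)CC)CCC=C(C)C | intermediate
3 | (4S)-4-methyl-4-(triethylsilyloxy)hex-5-enal | C=C[C@@](C)(O[Si](CC)(CC)CC)CCC=O | intermediate
4 | ethyl 2-(diethoxyphosphoryl)acrylate | C=C(C(=O)OCC)P(=O)(OCC)OCC | starting material
5 | 4-methoxybenzyl alcohol | COc1ccc(CO)cc1 | starting material
6 | sodium carbanion of ethyl 2-(diethoxyphosphoryl)-3-(4-methoxybenzyloxy)propanoate (not isolated) | [Na+].CCOC(=O)[C-](COCc1ccc(OC)cc1)P(=O)(OCC)OCC | intermediate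
7 | ethyl (2E,6S)-2-[(4-methoxybenzyloxy)methyl]-6-methyl-6-(triethylsilyloxy)octa-2,7-dienoate | C=C[C@@](C)(O[Si](CC)(CC)CC)CC/C=C(\COCc1ccc(OC)cc1)C(=O)OCC | intermediate
8 | (2Z,6S)-2-[(4-methoxybenzyloxy)methyl]-6-methyl-6-(triethylsilyloxy)octa-2,7-dien-1-ol (CH2OH trans to the chain) | C=C[C@@](C)(O[Si](CC)(CC)CC)CC/C=C(\COCc1ccc(OC)cc1)CO | intermediate
9 | [(2R,3S)-2-[(4-methoxybenzyloxy)methyl]-3-[(3S)-3-methyl-3-(triethylsilyloxy)pent-4-enyl]oxiran-2-yl]methanol | C=C[C@@](C)(O[Si](CC)(CC)CC)CC[C@@H]1O[C@]1(CO)COCc1ccc(OC)cc1 | intermediate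
10 | Meldrum's acid (2,2-dimethyl-1,3-dioxane-4,6-dione) | CC1(C)OC(=O)CC(=O)O1 | starting material
11 | but-3-enoic acid | C=CCC(=O)O | starting material
12 | 5-(1-hydroxybut-3-enylidene)-2,2-dimethyl-1,3-dioxane-4,6-dione | C=CCC(O)=C1C(=O)OC(C)(C)OC1=O | intermediate
13 | but-3-enoylketene (not isolated) | C=CCC(=O)C=C=O | intermediate
14 | {(2S,3S)-2-[(4-methoxybenzyloxy)methyl]-3-[(3S)-3-methyl-3-(triethylsilyloxy)pent-4-enyl]oxiran-2-yl}methyl 3-oxohex-5-enoate (same geometry as 9) | C=C[C@@](C)(O[Si](CC)(CC)CC)CC[C@@H]1O[C@]1(COC(=O)CC(=O)CC=C)COCc1ccc(OC)cc1 | intermediate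
15 | hydroxy-δ-lactone: 3-(but-3-enoyl)-5-hydroxy-5-[(4-methoxybenzyloxy)methyl]-4-[(3S)-3-methyl-3-(triethylsilyloxy)pent-4-enyl]tetrahydropyran-2-one, C8 inverted and C12 retained (not isolated) | C=C[C@@](C)(O[Si](CC)(CC)CC)CC[C@H]2[C@H](C(=O)CC=C)C(=O)OC[C@]2(COCc1ccc(OC)cc1)O | intermediate
16 | (3R,4S,5R)-3-(but-3-enoyl)-5-(hydroxymethyl)-5-[(4-methoxybenzyloxy)methyl]-4-[(3S)-3-methyl-3-(triethylsilyloxy)pent-4-enyl]dihydrofuran-2(3H)-one (keto lactone alcohol; C8, C9, C12 as in the target) | C=C[C@@](C)(O[Si](CC)(CC)CC)CC[C@H]2[C@H](C(=O)CC=C)C(=O)O[C@@]2(COCc1ccc(OC)cc1)CO | intermediate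
17 | C16 tert-butyldimethylsilyl ether of the keto lactone (configuration as 16) | C=C[C@@](C)(O[Si](CC)(CC)CC)CC[C@H]2[C@H](C(=O)CC=C)C(=O)O[C@@]2(COCc1ccc(OC)cc1)CO[Si](C)(C)C(C)(C)C | intermediate
18 | silylated triol: C10 primary OH, C12 tertiary OH, C1 carbinol as epimer mixture (C5, C8, C9, C12 as in the target) | C=C[C@@](C)(O[Si](CC)(CC)CC)CC[C@@H]([C@@H](CO)C(O)CC=C)[C@](O)(COCc1ccc(OC)cc1)CO[Si](C)(C)C(C)(C)C | intermediate
19 | primary (C10) tosylate of the triol (not isolated) | C=C[C@@](C)(O[Si](CC)(CC)CC)CC[C@@H]([C@@H](COS(=O)(=O)c1ccc(C)cc1)C(O)CC=C)[C@](O)(COCc1ccc(OC)cc1)CO[Si](C)(C)C(C)(C)C | intermediate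
20 | ring-B tetrahydrofuran with C1 carbinol (epimer mixture), C5–OTES, C13–OPMB, C16–OTBS; C7 chain trans to the C1 arm and cis to CH2OTBS | C=C[C@@](C)(O[Si](CC)(CC)CC)CC[C@H]2[C@H](C(O)CC=C)CO[C@@]2(COCc1ccc(OC)cc1)CO[Si](C)(C)C(C)(C)C | intermediate
21 | ring-B allyl ketone (C1=O), C5–OTES, C13–OPMB, C16–OTBS | C=C[C@@](C)(O[Si](CC)(CC)CC)CC[C@H]2[C@H](C(=O)CC=C)CO[C@@]2(COCc1ccc(OC)cc1)CO[Si](C)(C)C(C)(C)C | intermediate
22 | keto diol: C16–OH and C5–OH free, C13–OPMB | C=C[C@@](C)(O)CC[C@H]2[C@H](C(=O)CC=C)CO[C@@]2(COCc1ccc(OC)cc1)CO | intermediate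
23 | bicyclic keto diol: rings A and B trans-fused, C1 ketone, C3=C4 Z, C5 S | O=C1C/C=C\[C@@](C)(O)CC[C@H]2[C@H]1CO[C@@]2(COCc3ccc(OC)cc3)CO | intermediate
24 | bicyclic diol with exocyclic methylene at C1 (C13–OPMB, C16–OH, C5–OH) | C=C1C/C=C\[C@@](C)(O)CC[C@H]2[C@H]1CO[C@@]2(COCc3ccc(OC)cc3)CO | intermediate
25 | stearoyl chloride (octadecanoyl chloride) | CCCCCCCCCCCCCCCCCC(=O)Cl | starting material
26 | C16 stearate with C13 PMB ether | C=C1C/C=C\[C@@](C)(O)CC[C@H]2[C@H]1CO[C@@]2(COCc3ccc(OC)cc3)COC(=O)CCCCCCCCCCCCCCCCC | intermediate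
27 | C16 stearate with free C13 primary alcohol | C=C1C/C=C\[C@@](C)(O)CC[C@H]2[C@H]1CO[C@@]2(CO)COC(=O)CCCCCCCCCCCCCCCCC | intermediate
28 | C13 aldehyde (C16 stearate) | C=C1C/C=C\[C@@](C)(O)CC[C@H]2[C@H]1CO[C@@]2(C=O)COC(=O)CCCCCCCCCCCCCCCCC | intermediate
29 | (triphenylphosphoranylidene)acetaldehyde | O=CC=P(c1ccccc1)(c1ccccc1)c1ccccc1 | starting material
30 | (E)-enal on C12 (C13=C14 E, C16 stearate) | C=C1C/C=C\[C@@](C)(O)CC[C@H]2[C@H]1CO[C@@]2(/C=C/C=O)COC(=O)CCCCCCCCCCCCCCCCC | intermediate
31 | isopropyltriphenylphosphonium iodide | CC(C)[P+](c1ccccc1)(c1ccccc1)c1ccccc1.[I-] | starting material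
32 | isopropylidenetriphenylphosphorane (not isolated) | CC(C)=P(c1ccccc1)(c1ccccc1)c1ccccc1 | intermediate
33 | CNP0274030.1: stearate of the trans-fused ring A/ring B diol, 5S, 8S, 9R, 12R, C3=C4 Z, (E)-4-methylpenta-1,3-dienyl on C12 | C=C1C/C=C\[C@@](C)(O)CC[C@H]2[C@H]1CO[C@@]2(/C=C/C=C(C)C)COC(=O)CCCCCCCCCCCCCCCCC | target

Total step count: 20
Longest linear sequence: 19 steps (steps 1–5 and 7–20; step 6 is a one-step side branch)

Steps most likely to fail

1. Step 8. What may go wrong: base-induced migration of the allyl-ketone double bond into conjugation, or retro-Claisen and acyl-transfer cleavage of the keto ester, outrunning the slow 6-endo epoxide opening. The fallback sets out from 9 and comes back at 17. Compound 9 is acetoacetylated with 2,2,6-trimethyl-4H-1,3-dioxin-4-one (toluene, 110 °C) to the acetoacetate ester F1, whose methyl ketone has no double bond to migrate. KOt-Bu then effects the same alkylation and acyl shift to the α-acetyl γ-lactone alcohol F2, and silylation (TBSCl, imidazole) gives the silyl ether F3. Its dianion (NaH, then n-BuLi, THF, −78 °C) adds through the terminal carbon to phenyl vinyl sulfoxide to give the sulfoxide F4. Thermal syn-elimination (toluene, 110 °C, CaCO3) then unveils the allyl ketone, which is 17.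

2. Step 14. What may go wrong: oligomerisation by cross-metathesis and ruthenium hydride migration of the allyl double bond, the nine-membered closure being too slow on the sp3-rich tetrahydrofuran. The fallback sets out from 16 and comes back at 23; it closes the carbocycle two oxidation levels earlier, on the β-keto lactone, whose enol form holds C1, C9 and C10 in one plane. HF·pyridine cleaves the TES ether of 16 to the lactone diol F5, and metathesis under the conditions of step 14 gives the bicyclic keto lactone F6. TBSCl/imidazole silylates the primary hydroxyl to the silyl ether F7, and LiAlH4 gives the tetraol F8. TsCl/Et3N and then KOt-Bu close ring B through the primary tosylate F9 to the tetrahydrofuran diol F10. Dess–Martin oxidation gives the ketone F11, and HF·pyridine removes the TBS ether to give 23.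

3. Step 10. What may go wrong: deprotonation of the acidic C9–H by hydride, which stalls the reduction at the enolate and opens elimination to unsaturated by-products. The fallback sets out from 17 and comes back at 18. Luche reduction (NaBH4, CeCl3·7H2O, MeOH, −78 °C) first converts the ketone into the β-hydroxy lactone F12, which is no longer C–H acidic, and LiBH4 (THF, 0 °C → rt) then opens the lactone to 18.

Further compounds
F1 | step 8 | acetoacetate ester of epoxy alcohol 9 | C=C[C@@](C)(O[Si](CC)(CC)CC)CC[C@@H]1O[C@]1(COC(=O)CC(C)=O)COCc1ccc(OC)cc1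
F2 | step 8 | α-acetyl γ-lactone alcohol (methyl-ketone analogue of 16) | C=C[C@@](C)(O[Si](CC)(CC)CC)CC[C@H]2[C@H](C(C)=O)C(=O)O[C@@]2(COCc1ccc(OC)cc1)CO
F3 | step 8 | C16 tert-butyldimethylsilyl ether of the α-acetyl γ-lactone | C=C[C@@](C)(O[Si](CC)(CC)CC)CC[C@H]2[C@H](C(C)=O)C(=O)O[C@@]2(COCc1ccc(OC)cc1)CO[Si](C)(C)C(C)(C)C
F4 | step 8 | 4-(phenylsulfinyl)butanoyl lactone (sulfoxide precursor of the allyl ketone) | C=C[C@@](C)(O[Si](CC)(CC)CC)CC[C@H]2[C@H](C(=O)CCCS(=O)c1ccccc1)C(=O)O[C@@]2(COCc1ccc(OC)cc1)CO[Si](C)(C)C(C)(C)C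
F5 | step 14 | keto lactone diol (16 without the TES group) | C=C[C@@](C)(O)CC[C@H]2[C@H](C(=O)CC=C)C(=O)O[C@@]2(COCc1ccc(OC)cc1)CO
F6 | step 14 | bicyclic keto lactone diol (ring A closed, C3=C4 Z) | O=C1C/C=C\[C@@](C)(O)CC[C@H]2[C@H]1C(=O)O[C@@]2(COCc3ccc(OC)cc3)CO
F7 | step 14 | C16 tert-butyldimethylsilyl ether of the bicyclic keto lactone | O=C1C/C=C\[C@@](C)(O)CC[C@H]2[C@H]1C(=O)O[C@@]2(COCc3ccc(OC)cc3)CO[Si](C)(C)C(C)(C)C
F8 | step 14 | cyclononene tetraol (C1, C5, C10 and C12 hydroxyls; C1 epimer mixture) | OC1C/C=C\[C@@](C)(O)CC[C@@H]([C@H]1CO)[C@](O)(COCc3ccc(OC)cc3)CO[Si](C)(C)C(C)(C)C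
F9 | step 14 | primary (C10) tosylate of the tetraol (not isolated) | OC1C/C=C\[C@@](C)(O)CC[C@@H]([C@H]1COS(=O)(=O)c3ccc(C)cc3)[C@](O)(COCc3ccc(OC)cc3)CO[Si](C)(C)C(C)(C)C
F10 | step 14 | bicyclic tetrahydrofuran diol (C1 carbinol, C5–OH, C16–OTBS) | OC1C/C=C\[C@@](C)(O)CC[C@H]2[C@H]1CO[C@@]2(COCc3ccc(OC)cc3)CO[Si](C)(C)C(C)(C)C
F11 | step 14 | bicyclic ketone with C16–OTBS and free C5–OH | O=C1C/C=C\[C@@](C)(O)CC[C@H]2[C@H]1CO[C@@]2(COCc3ccc(OC)cc3)CO[Si](C)(C)C(C)(C)C
F12 | step 10 | β-hydroxy lactone (C1 carbinol, lactone intact) | C=C[C@@](C)(O[Si](CC)(CC)CC)CC[C@H]2[C@H](C(O)CC=C)C(=O)O[C@@]2(COCc1ccc(OC)cc1)CO[Si](C)(C)C(C)(C)C
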